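**Assumption:** the target, 2,3,4,6-tetrabromo-1-methyl-1H-indole, has no stereocentre and no stereoaxis, so it is achiral and "single enantiomer" needs no stereocontrol.

**Retrosynthetic overview**
1. The obvious end-game (C2/C3 dibromination of 4,6-dibromo-1-methylindole) is avoided; the pyrrole ring is instead closed last, with both of its bromines set in the ring-forming step.
2. Target 7 ⇐ indolium bromide 6 (loss of MeBr) ⇐ 5-endo-dig bromocyclization of bromoalkyne 5 (forms N1–C2 and C3–Br; C2–Br arrives on the alkyne).
3. Bromoalkyne 5 ⇐ gem-dibromoolefin 4 (E2) ⇐ aldehyde 3 (Ramirez/Corey–Fuchs olefination).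
4. Aldehyde 3 ⇐ SNAr of 2,4-dibromo-6-fluorobenzaldehyde 1 with dimethylamine 2.
5. Ring order: the benzene ring is bought with the 4,6-dibromo pattern in place; the pyrrole ring is the only ring formed (step 4).

**Route**

Step 1
Reactants: 1 2,4-dibromo-6-fluorobenzaldehyde; 2 dimethylamine (2 M in THF, 1.5 equiv)
Product: 3 2,4-dibromo-6-(dimethylamino)benzaldehyde
Conditions: K2CO3 (2 equiv), DMSO, 50 °C, 6 h
Reagents that add atoms: none
Why: SNAr ortho to the formyl group, where fluoride is displaced far faster than either activated bromide because Meisenheimer addition is rate-limiting (F ≫ Br), and the NMe2 group once installed deactivates the ring toward a second substitution; no stereocentre is formed.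

Step 2
Reactants: 3 2,4-dibromo-6-(dimethylamino)benzaldehyde
Product: 4 3,5-dibromo-2-(2,2-dibromoethenyl)-N,N-dimethylaniline
Conditions: CBr4 (2 equiv), PPh3 (2 equiv), Zn dust (2 equiv), CH2Cl2, rt, 24 h; then 3, 0 °C → rt, dark
Reagents that add atoms: carbon tetrabromide BrC(Br)(Br)Br
Why: Ramirez gem-dibromoolefination (first half of the Corey–Fuchs sequence), a Wittig reaction of Ph3P=CBr2 with a non-enolisable aryl aldehyde, run in the zinc variant so that no Ph3PBr2/HBr is present to attack the basic aniline; no stereocentre is formed.

Step 3
Reactants: 4 3,5-dibromo-2-(2,2-dibromoethenyl)-N,N-dimethylaniline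
Product: 5 3,5-dibromo-2-(bromoethynyl)-N,N-dimethylaniline
Conditions: NaHMDS (1.2 equiv), THF, −78 °C, 30 min; aq NH4Cl
Reagents that add atoms: none
Why: anti-E2 dehydrobromination of the vinylic H with the bromine trans to it gives the 1-bromoalkyne, and a hindered amide base at −78 °C neither exchanges the aryl bromides nor generates an aryne; no stereocentre is formed.

Step 4
Reactants: 5 3,5-dibromo-2-(bromoethynyl)-N,N-dimethylaniline
Product: 7 2,3,4,6-tetrabromo-1-methyl-1H-indole, via 2,3,4,6-tetrabromo-1,1-dimethylindolium bromide 6 (not isolated)
Conditions: Br2 (1.05 equiv, 0.1 M in CH2Cl2, added over 30 min), CH2Cl2, −78 °C → rt, dark; aq Na2S2O3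
Reagents that add atoms: bromine BrBr
Why: Proposed new method: Br2 activates the C≡C of 5 as a bridged bromirenium ion, the ortho NMe2 nitrogen opens it anti in the only geometrically possible 5-endo-dig mode at the bromine-bearing alkyne carbon (whose cationic character is stabilised by the bromine lone pairs) to give indolium bromide 6 with C2–Br and C3–Br in place, and bromide then removes one N-methyl by SN2 (MeBr) to aromatise to 7; the closest known reaction type is the Larock electrophilic iodocyclization of N,N-dialkyl-2-alkynylanilines to 3-haloindoles, extended here to a 1-bromoalkyne and Br2, and no stereocentre is formed.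

**Compound list**
1 | 2,4-dibromo-6-fluorobenzaldehyde | O=Cc1c(F)cc(Br)cc1Br | starting material
2 | dimethylamine | CNC | starting material
3 | 2,4-dibromo-6-(dimethylamino)benzaldehyde | CN(C)c1cc(Br)cc(Br)c1C=O | intermediate
4 | 3,5-dibromo-2-(2,2-dibromoethenyl)-N,N-dimethylaniline | CN(C)c1cc(Br)cc(Br)c1C=C(Br)Br | intermediate
5 | 3,5-dibromo-2-(bromoethynyl)-N,N-dimethylaniline | CN(C)c1cc(Br)cc(Br)c1C#CBr | intermediate
6 | 2,3,4,6-tetrabromo-1,1-dimethyl-1H-indol-1-ium bromide | C[N+]1(C)C(Br)=C(Br)c2c(Br)cc(Br)cc21.[Br-] | intermediate
7 | 2,3,4,6-tetrabromo-1-methyl-1H-indole | Cn1c(Br)c(Br)c2c(Br)cc(Br)cc21 | target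

**Total step count:** 4
**Longest linear sequence:** 4 steps (1 → 3 → 4 → 5 → 7)

**Steps most likely to fail, with fallbacks**

Step 4 (key bromocyclization) is the riskiest. Br2 could brominate the dimethylaniline ring at the positions ortho or para to nitrogen, or simply add across the electron-poor bromoalkyne, before the nitrogen closes the ring. The fallback gives up the alkyne logic and sets out from 1. Compound 1 is heated with sarcosine ethyl ester hydrochloride and K2CO3 in DMF at 110 °C; SNAr at fluorine followed by intramolecular aldol condensation and dehydration gives ethyl 4,6-dibromo-1-methyl-1H-indole-2-carboxylate F1. Saponification with LiOH in THF/MeOH/H2O gives 4,6-dibromo-1-methyl-1H-indole-2-carboxylic acid F2. Treatment of F2 with Bu4NBr3 (2.2 equiv) and K3PO4 in MeCN at 60 °C brominates C3 and then effects ipso-bromodecarboxylation at C2, so the fallback comes back to the route at 7.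

Step 2 (gem-dibromoolefination) is second. The aldehyde in 3 is flanked by Br and NMe2 and is donor-deactivated, so the bulky ylide Ph3P=CBr2 may add slowly, and the amine may interfere with bromophosphonium species. The fallback sets out from 3 and avoids phosphorus. Condensation with hydrazine hydrate in EtOH gives (E)-[2,4-dibromo-6-(dimethylamino)benzylidene]hydrazine F3. This N-unsubstituted hydrazone is then treated with CBr4, CuCl (10 mol %) and aqueous NH3 in DMSO at rt (copper-catalysed olefination with loss of N2), and the fallback comes back to the route at 4.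

Step 3 (dehydrobromination) is third. Excess strong base can attack the alkynyl bromine and give terminal-alkyne mixtures, and 5 may not tolerate basic conditions. The fallback sets out from 3, bypasses 4, and builds the triple bond first. Seyferth–Gilbert homologation with dimethyl (1-diazo-2-oxopropyl)phosphonate (Ohira–Bestmann reagent) and K2CO3 in MeOH at rt gives 3,5-dibromo-2-ethynyl-N,N-dimethylaniline F4. Neutral electrophilic bromination of the terminal alkyne with NBS and AgNO3 (10 mol %) in acetone at rt then installs the alkynyl bromine, and the fallback comes back to the route at 5.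

**Further compounds**
F1 | step 4 | ethyl 4,6-dibromo-1-methyl-1H-indole-2-carboxylate | CCOC(=O)c1cc2c(Br)cc(Br)cc2n1C
F2 | step 4 | 4,6-dibromo-1-methyl-1H-indole-2-carboxylic acid | Cn1c(C(=O)O)cc2c(Br)cc(Br)cc21
F3 | step 2 | (E)-[2,4-dibromo-6-(dimethylamino)benzylidene]hydrazine | CN(C)c1cc(Br)cc(Br)c1/C=N/N
F4 | step 3 | 3,5-dibromo-2-ethynyl-N,N-dimethylaniline | CN(C)c1cc(Br)cc(Br)c1C#C
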